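**Retrosynthetic overview**
1. Target ⇒ bicyclic vinylogous methyl ester without the C1 acyl group (bridgehead lithiation/acylation, then O-demethylation); C7 prenyl ⇒ C7 exocyclic methylene (exo-face hydroboration, B-alkyl Suzuki coupling) ⇒ C7 ketone.
2. C7 ketone and C2 carbonyl ⇒ tricyclic C7–O–C9 ketal of a methyl enol ether (ketal hydrolysis/oxidation; allylic oxidation).
3. Key disconnection C1–C8: Lewis-acid epoxide-opening cyclisation in which one of the two diastereotopic enol ethers of a 6,6-dialkyl-1,5-dimethoxycyclohexa-1,4-diene attacks a nerol-derived cis-epoxide; this sets C1, C5 and C8 and leaves the C7 oxygen exo.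
4. Diene ⇒ two C6 alkylations (prenyl bromide; (2S,3S)-epoxyneryl bromide from Sharpless epoxidation of nerol) of the Birch product of 1,3-dimethoxybenzene.
5. Ring order: ring A (C1–C5, C9) is the former arene; ring B (C1, C9, C5–C8) closes in the key step.

Assumption and conventions: the SMILES is taken literally. With C1 = acyl-bearing bridgehead, C5 = prenylated bridgehead and C9 = bridging ketone, the target is (1S,5S,7S,8R). On ring B, "endo" means the face carrying the C2–C4 bridge and "exo" the opposite face, so the target has 7-endo-prenyl, 8-endo-methyl and 8-exo-homoprenyl. Prenyl = 3-methylbut-2-en-1-yl; homoprenyl = 4-methylpent-3-en-1-yl. This numbering is used for all bicyclic intermediates.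

**Step 1**
Reactants: 1 1,3-dimethoxybenzene
Product: 2 1,5-dimethoxycyclohexa-1,4-diene
Conditions: Na, liquid NH3, t-BuOH, THF, −78 to −33 °C
Reagents that add atoms: none
Why: Birch reduction; both methoxy groups stay on the residual double bonds, giving the unconjugated bis(enol ether).

**Step 2**
Reactants: 2 1,5-dimethoxycyclohexa-1,4-diene; 3 1-bromo-3-methylbut-2-ene (prenyl bromide)
Product: 5 1,5-dimethoxy-6-prenylcyclohexa-1,4-diene, via lithiated diene 4 (not isolated)
Conditions: t-BuLi, THF/HMPA, −78 °C; then 3, −78 °C to rt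
Reagents that add atoms: none
Why: Deprotonation at the doubly allylic C6 between the two enol-ether carbons and SN2 alkylation at the central carbon of the pentadienyl anion; no stereocentre is formed.

**Step 3**
Reactants: 6 nerol
Product: 7 (2R,3S)-2,3-epoxynerol, [(2R,3S)-3-methyl-3-(4-methylpent-3-en-1-yl)oxiran-2-yl]methanol
Conditions: Ti(OiPr)4 (10 mol%), D-(−)-diisopropyl tartrate (12 mol%), t-BuOOH, 4 Å molecular sieves, CH2Cl2, −20 °C
Reagents that add atoms: tert-butyl hydroperoxide, CC(C)(C)OO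
Why: Katsuki–Sharpless asymmetric epoxidation; the D-tartrate ligand delivers oxygen to the face of the allylic Z-alkene that gives the (2R,3S) cis-epoxide (about 90–94% ee expected), and the remote trisubstituted alkene is untouched.

**Step 4**
Reactants: 7 (2R,3S)-2,3-epoxynerol
Product: 9 (2S,3S)-3-(bromomethyl)-2-methyl-2-(4-methylpent-3-en-1-yl)oxirane, via epoxy mesylate 8 (not isolated)
Conditions: MsCl, Et3N, CH2Cl2, −20 °C; then LiBr, THF, 0 °C to rt
Reagents that add atoms: methanesulfonyl chloride, CS(=O)(=O)Cl (its atoms stay only in 8); LiBr, [Li+].[Br-]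
Why: Mesylation and SN2 displacement at the primary carbon; both epoxide stereocentres are untouched (the descriptor at the CH carbon changes only because of CIP priorities).

**Step 5**
Reactants: 5 1,5-dimethoxy-6-prenylcyclohexa-1,4-diene; 9 (2S,3S)-epoxyneryl bromide
Product: 11 1,5-dimethoxy-6-prenyl-6-{[(2R,3S)-3-methyl-3-(4-methylpent-3-en-1-yl)oxiran-2-yl]methyl}cyclohexa-1,4-diene, via lithiated prenyl diene 10 (not isolated)
Conditions: s-BuLi, THF, −78 to −40 °C; then 9, −78 to 0 °C
Reagents that add atoms: none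
Why: Second C6 deprotonation and SN2 alkylation at the primary bromide (faster than attack on the trisubstituted epoxide) build the quaternary carbon; no new stereocentre arises.

**Step 6 (key step)**
Reactants: 11 the bis(enol ether) epoxide
Product: 12 7,9-epoxy-4,9-dimethoxy-8-endo-methyl-5-prenyl-8-exo-homoprenylbicyclo[3.3.1]non-3-ene (tricyclic mixed ketal; oxygen bridge from the exo face of C7 to C9)
Conditions: TMSOTf (1.1 equiv), 2,6-lutidine, CH2Cl2, −78 °C
Reagents that add atoms: none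
Why: Group-selective cationic epoxide-opening (Prins-type) cyclisation, a known reaction type for the trans-epoxide analogue: the silyl-activated epoxide is opened at its tertiary carbon with inversion by the enol-ether arm that reaches it through a chair-like array with the C7–O bond equatorial (exo), which fixes C1, C5 and C8 (homoprenyl exo, methyl endo) from the epoxide configuration, and the C7 oxygen then traps the C9 oxocarbenium ion as the bridging ketal.

**Step 7**
Reactants: 12 the tricyclic ketal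
Product: 13 7,9-epoxy-4,9-dimethoxy-8-endo-methyl-5-prenyl-8-exo-homoprenylbicyclo[3.3.1]non-3-en-2-one
Conditions: Pd(OH)2 on carbon (cat.), t-BuOOH, K2CO3, CH2Cl2, 0 °C
Reagents that add atoms: tert-butyl hydroperoxide, CC(C)(C)OO
Why: Radical allylic oxidation; the C2 methylene next to the electron-rich enol ether is the most activated C–H site and is converted via the allylic peroxide into the vinylogous ester carbonyl.

**Step 8**
Reactants: 13 the ketal vinylogous ester
Product: 15 4-methoxy-8-endo-methyl-5-prenyl-8-exo-homoprenylbicyclo[3.3.1]non-3-ene-2,7,9-trione, via C7-exo-hydroxy diketone 14 (not isolated)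
Conditions: CrO3, H2SO4, H2O, acetone, 0 °C, 20 min
Reagents that add atoms: water, O
Why: Acid hydrolysis of the strained bicyclic mixed ketal (cleavage of the C9–O bridge bond) frees the C9 ketone and the C7 alcohol, which chromic acid oxidises in the same flask; the vinylogous ester and trisubstituted alkenes survive the short, cold exposure.

**Step 9**
Reactants: 15 the 2,7,9-trione
Product: 16 4-methoxy-8-endo-methyl-7-methylidene-5-prenyl-8-exo-homoprenylbicyclo[3.3.1]non-3-ene-2,9-dione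
Conditions: Ph3PCH3Br, KOt-Bu, THF, 0 °C to rt
Reagents that add atoms: methyltriphenylphosphonium bromide, C[P+](c1ccccc1)(c1ccccc1)c1ccccc1.[Br-]
Why: Wittig methylenation, selective for the C7 ketone because the C9 ketone is flanked by a quaternary and a bridgehead carbon and the vinylogous ester carbonyl is unreactive; no stereocentre is formed.

**Step 10**
Reactants: 16 the C7 methylidene compound; 17 1-bromo-2-methylprop-1-ene
Product: 19 4-methoxy-8-endo-methyl-5-prenyl-7-endo-prenyl-8-exo-homoprenylbicyclo[3.3.1]non-3-ene-2,9-dione, via B-alkyl-9-BBN 18 (not isolated)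
Conditions: 9-BBN, THF, 0 °C to rt; then 17, Pd(dppf)Cl2 (5 mol%), AsPh3, Cs2CO3, DMF/H2O, rt
Reagents that add atoms: 9-borabicyclo[3.3.1]nonane, [H]B1C2CCCC1CCC2 (its boron stays only in 18)
Why: Hydroboration then B-alkyl Suzuki–Miyaura coupling: 9-BBN adds only to the 1,1-disubstituted alkene and delivers H to C7 from the exo face because the endo face is shielded by the C2–C4 bridge, so the CH2B arm, and hence the prenyl group, ends up endo (7S).

**Step 11**
Reactants: 19 the 7-endo-prenyl vinylogous ester; 20 2-methylpropanoyl chloride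
Product: 24 4-methoxy-8-endo-methyl-1-(2-methylpropanoyl)-5-prenyl-7-endo-prenyl-8-exo-homoprenyl-3-(trimethylsilyl)bicyclo[3.3.1]non-3-ene-2,9-dione, via C3-lithio vinylogous ester 21 (not isolated), via C3-silyl vinylogous ester 22 (not isolated), via bridgehead-lithio species 23 (not isolated)
Conditions: LiTMP (1.1 equiv), THF, −78 °C; TMSCl (1.05 equiv); LiTMP (2.5 equiv), −78 to −40 °C; then 20, −78 °C
Reagents that add atoms: chlorotrimethylsilane, C[Si](C)(C)Cl
Why: The more accessible vinylic C3–H is first blocked as the silane, then bridgehead lithiation at C1 (a carbanion flanked by two carbonyls that cannot become an enolate) and C-acylation install the acyl group; the C1 configuration is fixed by the bicycle.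

**Step 12**
Reactants: 24 the C1-acyl C3-silyl vinylogous ester
Product: 26 (1S,5S,7S,8R)-4-hydroxy-8-methyl-5,7-bis(3-methylbut-2-en-1-yl)-8-(4-methylpent-3-en-1-yl)-1-(2-methylpropanoyl)bicyclo[3.3.1]non-3-ene-2,9-dione (target), via C3-silyl diketone 25 (not isolated)
Conditions: LiCl, DMSO, 120 °C; then 1 M HCl work-up
Reagents that add atoms: none
Why: Krapcho-type SN2 demethylation of the vinylogous ester by chloride gives the diketonate, whose C3 silyl group is lost by C-to-O silyl shift and hydrolysis on acidic work-up; no stereocentre is touched.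

**Compound list**
1 | 1,3-dimethoxybenzene | COc1cccc(OC)c1 | starting material
2 | 1,5-dimethoxycyclohexa-1,4-diene | COC1=CCC=C(OC)C1 | intermediate
3 | 1-bromo-3-methylbut-2-ene (prenyl bromide) | CC(C)=CCBr | starting material
4 | (2,6-dimethoxycyclohexa-2,5-dien-1-yl)lithium | [Li]C1C(OC)=CCC=C1OC | intermediate
5 | 1,5-dimethoxy-6-prenylcyclohexa-1,4-diene | COC1=CCC=C(OC)C1CC=C(C)C | intermediate
6 | nerol, (2Z)-3,7-dimethylocta-2,6-dien-1-ol | CC(C)=CCC/C(C)=C\CO | starting material
7 | [(2R,3S)-3-methyl-3-(4-methylpent-3-en-1-yl)oxiran-2-yl]methanol | CC(C)=CCC[C@]1(C)O[C@@H]1CO | intermediate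
8 | [(2R,3S)-3-methyl-3-(4-methylpent-3-en-1-yl)oxiran-2-yl]methyl methanesulfonate | CC(C)=CCC[C@]1(C)O[C@@H]1COS(C)(=O)=O | intermediate
9 | (2S,3S)-3-(bromomethyl)-2-methyl-2-(4-methylpent-3-en-1-yl)oxirane | CC(C)=CCC[C@]1(C)O[C@@H]1CBr | intermediate
10 | [2,6-dimethoxy-1-prenylcyclohexa-2,5-dien-1-yl]lithium | [Li]C1(CC=C(C)C)C(OC)=CCC=C1OC | intermediate
11 | 1,5-dimethoxy-6-prenyl-6-{[(2R,3S)-3-methyl-3-(4-methylpent-3-en-1-yl)oxiran-2-yl]methyl}cyclohexa-1,4-diene | COC1=CCC=C(OC)C1(CC=C(C)C)C[C@H]2O[C@@]2(C)CCC=C(C)C | intermediate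
12 | 7,9-epoxy-4,9-dimethoxy-8-endo-methyl-5-prenyl-8-exo-homoprenylbicyclo[3.3.1]non-3-ene (exo oxygen bridge C7–O–C9) | CO[C@]12O[C@@H]3C[C@@]1(CC=C(C)C)C(OC)=CC[C@H]2[C@]3(C)CCC=C(C)C | intermediate
13 | 7,9-epoxy-4,9-dimethoxy-8-endo-methyl-5-prenyl-8-exo-homoprenylbicyclo[3.3.1]non-3-en-2-one | CO[C@]12O[C@@H]3C[C@@]1(CC=C(C)C)C(OC)=CC(=O)[C@H]2[C@]3(C)CCC=C(C)C | intermediate
14 | 7-exo-hydroxy-4-methoxy-8-endo-methyl-5-prenyl-8-exo-homoprenylbicyclo[3.3.1]non-3-ene-2,9-dione | CC(C)=CCC[C@]1(C)[C@H](O)C[C@]2(CC=C(C)C)C(=O)[C@H]1C(=O)C=C2OC | intermediate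
15 | 4-methoxy-8-endo-methyl-5-prenyl-8-exo-homoprenylbicyclo[3.3.1]non-3-ene-2,7,9-trione | CC(C)=CCC[C@]1(C)C(=O)C[C@]2(CC=C(C)C)C(=O)[C@H]1C(=O)C=C2OC | intermediate
16 | 4-methoxy-8-endo-methyl-7-methylidene-5-prenyl-8-exo-homoprenylbicyclo[3.3.1]non-3-ene-2,9-dione | CC(C)=CCC[C@]1(C)C(=C)C[C@]2(CC=C(C)C)C(=O)[C@H]1C(=O)C=C2OC | intermediate
17 | 1-bromo-2-methylprop-1-ene | CC(C)=CBr | starting material
18 | 7-endo-[(9-borabicyclo[3.3.1]nonan-9-yl)methyl]-4-methoxy-8-endo-methyl-5-prenyl-8-exo-homoprenylbicyclo[3.3.1]non-3-ene-2,9-dione | CC(C)=CCC[C@]1(C)[C@@H](CB3C4CCCC3CCC4)C[C@]2(CC=C(C)C)C(=O)[C@H]1C(=O)C=C2OC | intermediate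
19 | 4-methoxy-8-endo-methyl-5-prenyl-7-endo-prenyl-8-exo-homoprenylbicyclo[3.3.1]non-3-ene-2,9-dione | CC(C)=CCC[C@]1(C)[C@@H](CC=C(C)C)C[C@]2(CC=C(C)C)C(=O)[C@H]1C(=O)C=C2OC | intermediate
20 | 2-methylpropanoyl chloride | CC(C)C(Cl)=O | starting material
21 | C3-lithio derivative of 19 | CC(C)=CCC[C@]1(C)[C@@H](CC=C(C)C)C[C@]2(CC=C(C)C)C(=O)[C@H]1C(=O)C([Li])=C2OC | intermediate
22 | 3-(trimethylsilyl) derivative of 19 | CC(C)=CCC[C@]1(C)[C@@H](CC=C(C)C)C[C@]2(CC=C(C)C)C(=O)[C@H]1C(=O)C([Si](C)(C)C)=C2OC | intermediate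
23 | C1 (bridgehead) lithio derivative of 22 | CC(C)=CCC[C@]1(C)[C@@H](CC=C(C)C)C[C@]2(CC=C(C)C)C(=O)[C@@]1([Li])C(=O)C([Si](C)(C)C)=C2OC | intermediate
24 | 4-methoxy-8-endo-methyl-1-(2-methylpropanoyl)-5-prenyl-7-endo-prenyl-8-exo-homoprenyl-3-(trimethylsilyl)bicyclo[3.3.1]non-3-ene-2,9-dione | CC(C)=CCC[C@]1(C)[C@@H](CC=C(C)C)C[C@]2(CC=C(C)C)C(=O)[C@@]1(C(=O)C(C)C)C(=O)C([Si](C)(C)C)=C2OC | intermediate
25 | O-demethylated 24 (4-hydroxy, 3-trimethylsilyl) | CC(C)=CCC[C@]1(C)[C@@H](CC=C(C)C)C[C@]2(CC=C(C)C)C(=O)[C@@]1(C(=O)C(C)C)C(=O)C([Si](C)(C)C)=C2O | intermediate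
26 | (1S,5S,7S,8R)-4-hydroxy-8-methyl-5,7-bis(3-methylbut-2-en-1-yl)-8-(4-methylpent-3-en-1-yl)-1-(2-methylpropanoyl)bicyclo[3.3.1]non-3-ene-2,9-dione | CC(C)=CCC[C@]1(C)[C@@H](CC=C(C)C)C[C@]2(CC=C(C)C)C(=O)[C@@]1(C(=O)C(C)C)C(=O)C=C2O | target

**Step count and risks**
Total step count: 12. Longest linear sequence: 10 steps (steps 1, 2, 5–12 from 1; the nerol branch, steps 3, 4, 5–12, is equally long). The enantiomeric purity of 26 equals that of epoxide 7, since the rest of 11 is achiral.

Steps most likely to fail: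

Step 6. The cis-epoxide puts the homoprenyl group axial in the chair-like array, and the bis(enol ether) is acid-labile, so epoxide rearrangement or poor group selectivity may compete. Fallback, setting out from 11 and returning at 13: oxidise the doubly allylic ring CH2 of 11 (Pd(OH)2 on carbon, t-BuOOH, K2CO3) to the acid-stable cross-conjugated dienone 3,5-dimethoxy-4-prenyl-4-(epoxynerylmethyl)cyclohexa-2,5-dien-1-one F1. Then run the epoxide opening on F1 with BF3·OEt2 in CH2Cl2 at −78 to −20 °C. The α-carbon of one vinylogous ester arm attacks the tertiary epoxide carbon and the C7 oxygen closes the ketal, giving 13 directly, so step 7 is dropped.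

Step 10. 9-BBN may reduce a ring carbonyl, or the hindered neopentyl-type borane may couple poorly. Fallback, setting out from 15 and returning at 19: Wittig reaction of 15 with MeOCH2PPh3Cl/KHMDS gives the C7 methoxymethylidene enol ether F2. Mild acid (oxalic acid, wet THF) hydrolyses it with protonation of C7 from the exo face to the 7-endo aldehyde F3. NaBH4 (MeOH, −78 °C) reduces only the aldehyde to the 7-endo hydroxymethyl compound F4, and I2/PPh3/imidazole gives the 7-endo iodomethyl compound F5. A reductive cross-electrophile coupling of F5 with 17 (NiBr2·glyme, 4,4′-di-tert-butyl-2,2′-bipyridine, Zn, DMA) then gives 19.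

Step 11. The C1 bridgehead sits next to the quaternary C8, so direct acylation of the lithio species may be slow or low-yielding. Fallback, setting out from 19 and returning at 24: silylate C3 and isolate 22 (LiTMP, TMSCl), lithiate the bridgehead again and quench with I2 to give the C1 bridgehead iodide F6. Iodine–magnesium exchange with i-PrMgCl·LiCl at −78 °C and addition to 2-methylpropanal gives the C1 (1-hydroxy-2-methylpropyl) carbinol F7 (mixture at the carbinol carbon), and Dess–Martin periodinane oxidation gives 24.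

**Further compounds**
F1 | step 6 | 3,5-dimethoxy-4-prenyl-4-{[(2R,3S)-3-methyl-3-(4-methylpent-3-en-1-yl)oxiran-2-yl]methyl}cyclohexa-2,5-dien-1-one | COC1=CC(=O)C=C(OC)C1(CC=C(C)C)C[C@H]2O[C@@]2(C)CCC=C(C)C
F2 | step 10 | 4-methoxy-7-(methoxymethylidene)-8-endo-methyl-5-prenyl-8-exo-homoprenylbicyclo[3.3.1]non-3-ene-2,9-dione (E/Z mixture) | CC(C)=CCC[C@]1(C)C(=COC)C[C@]2(CC=C(C)C)C(=O)[C@H]1C(=O)C=C2OC
F3 | step 10 | 7-endo-formyl-4-methoxy-8-endo-methyl-5-prenyl-8-exo-homoprenylbicyclo[3.3.1]non-3-ene-2,9-dione | CC(C)=CCC[C@]1(C)[C@@H](C=O)C[C@]2(CC=C(C)C)C(=O)[C@H]1C(=O)C=C2OC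
F4 | step 10 | 7-endo-(hydroxymethyl)-4-methoxy-8-endo-methyl-5-prenyl-8-exo-homoprenylbicyclo[3.3.1]non-3-ene-2,9-dione | CC(C)=CCC[C@]1(C)[C@@H](CO)C[C@]2(CC=C(C)C)C(=O)[C@H]1C(=O)C=C2OC
F5 | step 10 | 7-endo-(iodomethyl)-4-methoxy-8-endo-methyl-5-prenyl-8-exo-homoprenylbicyclo[3.3.1]non-3-ene-2,9-dione | CC(C)=CCC[C@]1(C)[C@@H](CI)C[C@]2(CC=C(C)C)C(=O)[C@H]1C(=O)C=C2OC
F6 | step 11 | 1-iodo-4-methoxy-8-endo-methyl-5-prenyl-7-endo-prenyl-8-exo-homoprenyl-3-(trimethylsilyl)bicyclo[3.3.1]non-3-ene-2,9-dione | CC(C)=CCC[C@]1(C)[C@@H](CC=C(C)C)C[C@]2(CC=C(C)C)C(=O)[C@@]1(I)C(=O)C([Si](C)(C)C)=C2OC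
F7 | step 11 | 1-(1-hydroxy-2-methylpropyl)-4-methoxy-8-endo-methyl-5-prenyl-7-endo-prenyl-8-exo-homoprenyl-3-(trimethylsilyl)bicyclo[3.3.1]non-3-ene-2,9-dione | CC(C)=CCC[C@]1(C)[C@@H](CC=C(C)C)C[C@]2(CC=C(C)C)C(=O)[C@@]1(C(O)C(C)C)C(=O)C([Si](C)(C)C)=C2OC
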